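The constants come from no measurement; the flask was simulated.

Two slow things shape this flask: at the charge, gas enters solution more slowly than starting material takes it up, and afterwards the target is eaten over a time longer than the run.

starting material 17 mM; gas phase 0.83 mM (held); time 5.0 h

    gas phase ⇌ dissolved gas, rate k1*(csat - [dissolved gas]) (k1 = 0.0063 s⁻¹, csat = 0.83 mM)
    starting material + dissolved gas → target (k2 = 4.3 M⁻¹ s⁻¹)
    starting material → side product (k3 = 0.0017 s⁻¹)
    dissolved gas → decomposed reagent (k4 = 3.2 × 10⁻⁵ s⁻¹)
    dissolved gas + target → over-reaction product (k5 = 0.031 M⁻¹ s⁻¹)
    dissolved gas → decomposition product (k6 = 1.2 × 10⁻⁷ s⁻¹)

1. the target standing at 5.0 h, as a percentage of the starting material charged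
2. concentration of dissolved gas in solution at 5.0 h, in percent of saturation

I start from two extremes. Suppose passage is instant: [dissolved gas] stands at 0.83 mM, the route to target runs at 0.00357 s⁻¹ against 0.0017 s⁻¹ for the side product, and target takes a share of 67.7%. Suppose instead that dissolved gas is consumed as it arrives: the target's share at the charge is then supply against side reaction, 15.3%. This flask begins near the second extreme, because at the charge starting material consumes dissolved gas at 0.0731 s⁻¹, faster than the transfer coefficient of 0.0063 s⁻¹, and it drifts towards the first as [starting material] falls.

So I go round again and put [starting material] back into the gas balance. With supply balancing uptake, that gives an estimated [dissolved gas] of 0.0659 mM while [starting material] stands at its charge, and summing the local share over the starting material consumed gives an estimated peak of 4.79 mM of target, or 28.2% of the charge, which lies above the share at the charge and below the instant share.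

After that the target decays in pseudo-first-order fashion. Its over-reaction time 10.8 h, one over the over-reaction constant times the saturation concentration, is longer than the run. Counting the whole run as decay, I estimate survival at 62.9%, so I commit to 17.7%. With that target and no uptake by starting material, first-order losses of dissolved gas total 1.26 × 10⁻⁴ s⁻¹ against 0.0063 s⁻¹, which puts my estimate of saturation at 98.0%.

The forecast gives 18% and 98%, saying “only about 4.6 mM of target forms within the first half hour”, where my estimated peak is 4.79 mM.

This flask gives 17.5% and 98.1%. In a run of this flask with every passage made instant, a thousand times as fast, target at the asked time stands at 42.7%. The over-reaction time carries this flask's 21.9% of target at 2.50 h forward to 17.4% at the asked time.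

For the neighbour flask read at 20 h, the same over-reaction time carries the target's 17.5% forward to 4.36%. Computed, that flask holds 4.44% of target.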